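Count the activator.

the same everywhere: substrate 0.50 M
- green: activator 0.50 M; capture agent 0.15 M; temperature 80 °C; the very flask that is asked about, followed so far
- grey: activator 0.50 M; capture agent 0.15 M; temperature 75 °C; run made earlier
- flask: activator 0.500 M; capture agent 0.150 M; temperature 80 °C; time 40 h

| run | time / h | ring / % | substrate / % |
|---|---|---|---|
| green | 2.50 | 15.0 | 39.0 |
| green | 5.00 | 17.5 | 25.9 |
| green | 10.0 | 16.8 | 19.6 |
| green | 15.0 | 15.8 | 17.1 |
| green | 30.0 | 15.4 | 16.5 |
| grey | 2.50 | 10.9 | 49.3 |
| grey | 5.00 | 15.7 | 31.1 |
| grey | 10.0 | 16.6 | 21.1 |
| grey | 15.0 | 15.1 | 18.7 |
| grey | 30.0 | 14.7 | 15.6 |

(standard deviation of a reading: 0.5 percentage points)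

- Sunday's: at 40 h take out 90% of the ring then present, then wait 40 h
- Saturday's: at 40 h add activator, 50.0% of the amount charged, then wait 40 h
- Wednesday's: at 40 h raise the temperature by 20 K, then wait 40 h
- Thursday's: change nothing and wait 40 h more

- percent here means substrate units held: one open dimer counts as two
- removed ring is counted in
- what may be going on: activated form -> ring; capture agent + activated form -> trapped intermediate; substrate + activated form -> open dimer; activator + ring -> over-reaction product; substrate + activator -> activated form
- additions bring no volume worth counting

- ring, in percent of the substrate first charged, at 40 h
- what to do for the largest gain in ring; "none" if nothing gains more than 2 percentage points (Sunday's / Saturday's / Wednesday's / Thursday's / none)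
- ring present, with what was taken out counted in, in percent of the substrate first charged, after Sunday's
- ring present, with what was taken out counted in, in percent of the substrate first charged, after Wednesday's

The green run is the asked flask followed so far, and I read its substrate as a ladder of time constants, each the time in which the substrate would fall by a factor e at that interval's rate: 6.11 h between the first two readings, 36.6 h between 10.0 h and 15.0 h, and 420 h over the last interval, although that last rung is a fall of 0.6 percentage points against a scatter of 0.5 points on each reading. On the first rung the green ring reaches its highest reading, 17.5% at 5.00 h; on the last it barely moves. Substrate leaves by steps that need activator or the activated form made from it, so a time constant that grows this much longer while 16.5% of substrate remains points to activator as the limiting reagent, and the further wait is far shorter than the last rung.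

I therefore treat the fast steps as finished and keep one quantity, the spare: the activator charged, in substrate units, less one for each substrate unit gone, which is 16.5% at 30.0 h. Ring, activated form and trapped intermediate cost one activator per unit, over-reaction product costs two, and an open dimer costs one for its two units, so the spare equals the free activator plus over-reaction product less open dimers, each dimer counted once. Saturday's adds 50.0% in substrate units, more than the substrate and ring at the last readings together, so I expect it to cost ring. My own figure for the ring at 40 h is the last reading, 15.4%, give or take 0.5 points.

The forecast gives 15.3% (14.7% to 15.9%), chooses none, and puts Sunday's at 15.2% and Wednesday's at 15.2%, on the ground that “the flask is effectively dead”.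

The flask holds 15.4% of ring at 40 h, the best choice is none, and Sunday's and Wednesday's give 15.4% and 15.4%.

    activated form → ring (k = 0.0130 /min, Ea = 98.0 kJ/mol)
    capture agent + activated form → trapped intermediate (k = 0.0130 /M/min, Ea = 98.0 kJ/mol)
    substrate + activated form → open dimer (k = 0.0180 /M/min, Ea = 65.0 kJ/mol)
    activator + ring → over-reaction product (k = 0.0300 /M/min, Ea = 77.0 kJ/mol)
    substrate + activator → activated form (k = 0.0160 /M/min, Ea = 80.0 kJ/mol)
    (constants at 80 °C)

This ring is a finished yield: 0.00615% of the activator charge is free at 40.0 h, and Saturday's costs 14 points. The spare, a reading of 16.5% with the scatter of the substrate reading in it, goes with 17.1% for over-reaction product less dimers in this flask at 40.0 h. For the neighbour charged with 1.2 M of substrate, the spare is −13.2%, and its over-reaction product less dimers comes to −13.2%.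

The runs were generated by integration for an exercise, noise included.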